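The runs stem from a simulated flask with made-up constants, noise included.

Amounts first: the flask holds 0.015 M of L and saturation holds 0.94 mM of G, so if each L takes one G, the solution must be refilled about 16.0 times over.

the same everywhere: X 0.94 mM (held)
- summer: L 0.0075 M; run made earlier
- midnight: L 0.030 M; run made earlier
- flask: L 0.015 M; time 2.0 min

| run | time / s | Q / % | L / % |
|---|---|---|---|
| summer | 10.0 | 9.3 | 89.3 |
| summer | 20.0 | 18.3 | 77.8 |
| summer | 40.0 | 26.2 | 63.6 |
| summer | 90.0 | 33.4 | 40.0 |
| midnight | 25.0 | 17.7 | 80.0 |
| midnight | 50.0 | 30.4 | 67.8 |
| midnight | 80.0 | 31.9 | 53.5 |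
| midnight | 90.0 | 32.5 | 47.5 |

(each reading ± 1 percentage point)

- at the start none of X is in solution
- G is what X becomes in solution

1. how much Q there is at 2.0 min, in percent of the L charged
2. concentration of G in solution at 2.0 min, in percent of saturation

The first rung is the gas. Neither run shows a lag, and at 10.0 s the summer run already holds 9.3 % of Q, so we take G to be up within seconds and L to decay as pseudo-first-order. The last readings give rate constants of 0.0102 s⁻¹ in summer and 0.00827 s⁻¹ at midnight. The flask's charge is twice the summer one and half the midnight one, so we take their geometric mean, 0.00918 s⁻¹, which makes the lifetime of L 109 s.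

So we count lifetimes: N, the time run divided by the lifetime of L, is 1.10 for this flask, and the L left is exp(−N), or 33.2 %.

The next rung is the shortfall, the charge found neither as L nor as Q. In summer it grows from 1.4 percentage points at 10.0 s to 27 points at 90.0 s, and Q flattens meanwhile: 33.4 % at N = 0.916 in summer, 32.5 % at N = 0.744 at midnight. The flask's N is larger than both, so we commit to Q just under those readings. No reading shows G, so we name no figure for it.

The forecast gave 88 % of saturation for G and 34 % of Q, which is above both readings we hold to, holding that “the plateau depends on conversion”.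

The flask gives 31.3 % of Q and G at 88.0 % of saturation, with 33 % of L left where exp(−N) said 33.2 %.

    X ⇌ G, rate k1*(csat - [G]) (kL = 0.840 s⁻¹)
    L + G ⇌ Q (K = 3100 M⁻¹, k = 15.0 M⁻¹ s⁻¹)
    G + Q → D (k = 14.0 M⁻¹ s⁻¹)

At 0.824 min the flask makes Q 1.77 times as fast as it uses it up, each step taken net, and at 2.00 min that ratio is 0.728. So the flat stretch is a top that the flask has passed by the asked time, with Q at 31.6 % at 1.00 min and 31.3 % at 2.00 min.

Read the same flask at 3.0 min: N becomes 1.65, so exp(−N) says 19.2 % of L. It computes to 21 % of L and 23.9 % of Q.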